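3 questions are enough for this flask, in which X and G are charged nearly one to one and stand for the time asked below; the earlier runs give what c needs, but they do not show how much of G is bound, so fr stays a guess.

all flasks: G 0.0286 M
- delta: X 0.013 M; run made earlier
- gamma: X 0.052 M; run made earlier
- flask: X 0.026 M; time 25 min

| run | time / min | X / % | Z / % |
|---|---|---|---|
| delta | 1.33 | 20.6 | 77.6 |
| delta | 4.00 | 5.5 | 90.9 |
| delta | 8.00 | 1.4 | 93.9 |
| delta | 10.0 | 1.0 | 94.3 |
| delta | 15.0 | 0.7 | 94.5 |
| gamma | 1.33 | 68.8 | 24.6 |
| gamma | 2.50 | 65.9 | 22.4 |
| gamma | 4.00 | 63.4 | 18.8 |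
| gamma | 8.00 | 57.3 | 13.2 |
| gamma | 15.0 | 51.9 | 7.7 |

(each reading ± 0.3 percentage points)

* part of the X that has reacted at 25 min
* share of the unused G that is free and not bound as J, at 25 min

- the earlier runs do not show how much of G is bound; that part of a forecast is a guess

How much Z can G make? In the gamma run at 1.33 min, Z present plus half of what is missing from the balance comes to 0.0145 M, close to half the G charged, so I count two G per Z, which makes G the limiting reagent in the flask and leaves, after that fast first stage, cZ at 0.0143 M and cX at 0.0117 M.

What happens afterwards? In gamma, cX minus cZ holds at 44 percentage points from the first reading to the last, 0.0230 M, so X and Z vanish in pairs, and for such a pair loss ln(cX/cZ) climbs in a straight line whose slope is the gap times the pairing constant, which gamma's first and last readings put at 2.80 L mol⁻¹ min⁻¹.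

And if you simply take cX equal to cZ? Then 1/cX grows by k times time, and my first round gives 0.00643 M, but that is the weak spot, since by my count the flask enters the second stage with more Z than X, Z ahead by 0.00260 M; going round again with this gap, cZ/cX reaches 1.47, cX is 0.00558 M, and my c is 78.5%.

The forecast says 78% (74% to 82%) and fr 15% (1% to 50%), adding: “With X still present, free G should be scarcer, so fr is a guess”.

The flask gives c 78.4% and fr 2.02%, so the forecast's fr stood 13 points too high. At the asked time J stands at 0.0140 M while free G is 1.01% of its charge. Put back for 12.5 min, the pairing constant gives 70.5% of X used, and the flask has 70.3%.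

    X + Z → L (k = 2.80 L mol⁻¹ min⁻¹)
    X + G ⇌ D + Z (K = 1.10, k = 83.0 L mol⁻¹ min⁻¹)
    G + D ⇌ J, settled at all times (K = 2.20 × 10⁵ L mol⁻¹)

In the neighbour flask with 0.044 M of X, I count cX at 0.0297 M when the second stage begins, ahead of cZ by 0.0154 M, so the same line gives cX/cZ = 6.10, cZ = 0.00302 M and c = 58.1%. The computed neighbour gives 58.9%.

The earlier runs and the new flask are calculated with constants of no real substance; noise was put on by code.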